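The oxolane ring is numbered O1, C2 (aryl), C3 (CH2OH), C4 (aroyl), C5. The ketone carbon and the CH2OH carbon stand 1,4 to each other across C4–C3, a dissonant pattern. The aroyl–C4 bond is therefore cut to an acyl anion and a C3=C4 enoate. A carbene-catalysed Stetter reaction joins 3,4,5-trimethoxybenzaldehyde to a (2R)-2-aryl-2,5-dihydrofuran-3-carboxylate. Acyl group and hydrogen add to the same ring face, opposite the C2 aryl group, which sets C4 and C3 (2,3-cis, 3,4-trans) in one operation. The precursor comes from the same aldehyde by asymmetric Morita–Baylis–Hillman reaction, O-allylation and ring-closing metathesis. Its hexafluoroisopropyl ester serves as activating group until reduction.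

Key step: step 4

Remark: with the numbering above the target is (2S,3S,4R). The C2 aryl group and the C3 CH2OH group are cis, and the C3 CH2OH group and the C4 aroyl group are trans.

Step 1
Reactants: 1 3,4,5-trimethoxybenzaldehyde; 2 1,1,1,3,3,3-hexafluoropropan-2-yl acrylate
Product: 3 1,1,1,3,3,3-hexafluoropropan-2-yl 2-[(R)-hydroxy(3,4,5-trimethoxyphenyl)methyl]prop-2-enoate
Conditions: β-isocupreidine (10 mol %), DMF, −55 °C
Reagents that add atoms: none
Why: Asymmetric Morita–Baylis–Hillman reaction in which the quinuclidine nitrogen of β-isocupreidine adds to the activated acrylate and its phenolic OH organises the aldol and elimination steps by hydrogen bonding, so that an aromatic aldehyde of benzaldehyde-like electrophilicity should give the (R)-carbinol that becomes C2 of the ring.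

Step 2
Reactants: 3 Morita–Baylis–Hillman alcohol; 4 allyl bromide
Product: 5 1,1,1,3,3,3-hexafluoropropan-2-yl 2-[(R)-(prop-2-en-1-yloxy)(3,4,5-trimethoxyphenyl)methyl]prop-2-enoate
Conditions: Ag2O, 4 Å molecular sieves, CH2Cl2, dark, rt
Reagents that add atoms: none
Why: Silver-oxide-assisted Williamson O-allylation runs without a free alkoxide, so retro-aldol cleavage, oxa-Michael addition and acyl transfer of the active ester should be avoided, and no bond at the stereocentre is touched.

Step 3
Reactants: 5 allyl ether
Product: 6 1,1,1,3,3,3-hexafluoropropan-2-yl (2R)-2-(3,4,5-trimethoxyphenyl)-2,5-dihydrofuran-3-carboxylate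
Conditions: second-generation Grubbs catalyst (H2IMes)(PCy3)Cl2Ru=CHPh (5 mol %), CH2Cl2, 40 °C
Reagents that add atoms: none
Why: Ring-closing metathesis of the terminal allyl alkene with the 1,1-disubstituted acrylate alkene, a closure established for allyl ethers of Morita–Baylis–Hillman adducts, forms the C3=C4 bond of the five-membered ring with loss of ethene and leaves C2 unchanged.

Step 4
Reactants: 6 dihydrofuran ester; 1 3,4,5-trimethoxybenzaldehyde
Product: 8 1,1,1,3,3,3-hexafluoropropan-2-yl (2S,3R,4R)-4-(3,4,5-trimethoxybenzoyl)-2-(3,4,5-trimethoxyphenyl)oxolane-3-carboxylate, via Breslow enaminol 7 (not isolated)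
Conditions: 2-mesityl-6,7-dihydro-5H-pyrrolo[2,1-c][1,2,4]triazol-2-ium chloride (20 mol %), KN(SiMe3)2 (18 mol %), HN(SiMe3)2 removed in vacuo, toluene, 40 °C, argon
Reagents that add atoms: none
Why: Proposed new method: the free triazolylidene adds to aldehyde 1 and a proton shift gives the nucleophilic enaminol 7, whose former aldehyde carbon attacks the electrophilic C4 of enoate 6, after which the O–H proton passes to C3 of the ester enolate and loss of the carbene releases the ketone. The closest known reaction types are the intermolecular Stetter reaction of aromatic aldehydes with acrylates and fumarates, the intramolecular Stetter reaction of trisubstituted enoates and the carbene-catalysed syn hydroacylation of strained alkenes, so the new element is intermolecular addition to a cyclic, α-branched, β-substituted enoate, which the hexafluoroisopropyl ester and the allylic ring oxygen next to C4 make more electrophilic. No ring is closed. C4 is controlled by the C2 aryl group, which covers one face of the nearly flat dihydrofuran, so the bulky enaminol should bond on the opposite face (2,4-trans). C3 is controlled by the internal proton transfer through a five-membered array on the face that carries the new bond, a net syn hydroacylation that leaves the ester cis to the C2 aryl group and trans to the aroyl group, and removal of HN(SiMe3)2 suppresses protonation from outside. The step needs attack at C4 rather than at the ester carbonyl and on one ring face only, which the polarisation of C3=C4 by the ester, the shielding of the ester carbonyl by the C2 substituent and the C2 aryl group secure, while benzoin formation from 1 and acyl transfer to the carbene are reversible and the weakly basic carbene should leave C3–H and C4–H of 8 untouched.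

Step 5
Reactants: 8 keto ester
Product: 9 [(2S,3S,4R)-4-[hydroxy(3,4,5-trimethoxyphenyl)methyl]-2-(3,4,5-trimethoxyphenyl)oxolan-3-yl]methanol, both epimers at the new carbinol carbon
Conditions: LiAlH4, THF, −78 to 0 °C; then H2O/aq NaOH work-up
Reagents that add atoms: none
Why: Hydride reduction with LiAlH4 takes the active ester to the primary alcohol and the ketone to a carbinol faster than either α-position can enolise, so C3 and C4 are kept, and the new carbinol centre needs no control because step 6 removes it.

Step 6
Reactants: 9 diol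
Product: 10 (2S,3S,4R)-3-(hydroxymethyl)-4-(3,4,5-trimethoxybenzoyl)-2-(3,4,5-trimethoxyphenyl)oxolane (target)
Conditions: activated MnO2 (excess), CH2Cl2, rt
Reagents that add atoms: none
Why: Chemoselective MnO2 oxidation acts on the electron-rich benzylic alcohol and leaves the aliphatic primary alcohol alone, the 3,4-trans arrangement rules out hemiketal formation, and C4 already holds the more stable configuration next to the new ketone.

Compound list
1 | 3,4,5-trimethoxybenzaldehyde | COc1cc(C=O)cc(OC)c1OC | starting material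
2 | 1,1,1,3,3,3-hexafluoropropan-2-yl acrylate | C=CC(=O)OC(C(F)(F)F)C(F)(F)F | starting material
3 | 1,1,1,3,3,3-hexafluoropropan-2-yl 2-[(R)-hydroxy(3,4,5-trimethoxyphenyl)methyl]prop-2-enoate | C=C(C(=O)OC(C(F)(F)F)C(F)(F)F)[C@H](O)c1cc(OC)c(OC)c(OC)c1 | intermediate
4 | allyl bromide | C=CCBr | starting material
5 | 1,1,1,3,3,3-hexafluoropropan-2-yl 2-[(R)-(prop-2-en-1-yloxy)(3,4,5-trimethoxyphenyl)methyl]prop-2-enoate | C=CCO[C@H](c1cc(OC)c(OC)c(OC)c1)C(=C)C(=O)OC(C(F)(F)F)C(F)(F)F | intermediate
6 | 1,1,1,3,3,3-hexafluoropropan-2-yl (2R)-2-(3,4,5-trimethoxyphenyl)-2,5-dihydrofuran-3-carboxylate | O=C(OC(C(F)(F)F)C(F)(F)F)C1=CCO[C@@H]1c1cc(OC)c(OC)c(OC)c1 | intermediate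
7 | Breslow enaminol from 1 and the N-mesityl bicyclic triazolylidene | COc1cc(C(O)=C2N(c3c(C)cc(C)cc3C)N=C3CCCN23)cc(OC)c1OC | intermediate
8 | 1,1,1,3,3,3-hexafluoropropan-2-yl (2S,3R,4R)-4-(3,4,5-trimethoxybenzoyl)-2-(3,4,5-trimethoxyphenyl)oxolane-3-carboxylate | COc1cc(C(=O)[C@H]2CO[C@H](c3cc(OC)c(OC)c(OC)c3)[C@@H]2C(=O)OC(C(F)(F)F)C(F)(F)F)cc(OC)c1OC | intermediate
9 | [(2S,3S,4R)-4-[hydroxy(3,4,5-trimethoxyphenyl)methyl]-2-(3,4,5-trimethoxyphenyl)oxolan-3-yl]methanol, carbinol epimers | COc1cc(C(O)[C@H]2CO[C@H](c3cc(OC)c(OC)c(OC)c3)[C@@H]2CO)cc(OC)c1OC | intermediate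
10 | (2S,3S,4R)-3-(hydroxymethyl)-4-(3,4,5-trimethoxybenzoyl)-2-(3,4,5-trimethoxyphenyl)oxolane | COc1cc(C(=O)[C@H]2CO[C@H](c3cc(OC)c(OC)c(OC)c3)[C@@H]2CO)cc(OC)c1OC | target

Total step count: 6. Longest linear sequence: 6 steps (1 → 3 → 5 → 6 → 8 → 9 → 10).

Steps most likely to fail

Step 4 (proposed new method).
- **What may go wrong:** The enaminol may add too slowly to the hindered trisubstituted enoate, so that benzoin formation and acyl transfer from the active ester take over. Protonation of the enolate from outside may also erode the control at C3.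
- **Fallback:** It uses known chemistry, sets out from 6 and comes back at 10.
- **Reduction and protection:** i-Bu2AlH (CH2Cl2, −78 °C) reduces 6 to the allylic alcohol [(2R)-2-(3,4,5-trimethoxyphenyl)-2,5-dihydrofuran-3-yl]methanol F1. Silylation (t-BuMe2SiCl, imidazole) gives tert-butyldimethyl{[(2R)-2-(3,4,5-trimethoxyphenyl)-2,5-dihydrofuran-3-yl]methoxy}silane F2.
- **Hydroboration:** BH3·THF adds syn, anti to the C2 aryl group, with boron at the less substituted C4. H2O2/NaOH then gives (3R,4R,5S)-4-{[(tert-butyldimethylsilyl)oxy]methyl}-5-(3,4,5-trimethoxyphenyl)oxolan-3-ol F3, in which the 2,3-cis relation is fixed.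
- **Iodide:** An Appel reaction (I2, PPh3, imidazole) gives tert-butyl{[(2S,3S,4S)-4-iodo-2-(3,4,5-trimethoxyphenyl)oxolan-3-yl]methoxy}dimethylsilane F4.
- **Coupling:** A nickel-catalysed reductive cross-electrophile coupling with commercial 3,4,5-trimethoxybenzoyl chloride (NiCl2(MeOCH2CH2OMe), 4,4'-di-tert-butyl-2,2'-bipyridine, Zn, DMA) forms the same aroyl–C4 bond. It runs through a C4 radical that is captured on the face away from the two cis substituents and gives the tert-butyldimethylsilyl ether of the target F5.
- **Deprotection:** Bu4NF in THF then gives 10.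

Step 1.
- **What may go wrong:** Addition to the aldehyde may be slow at −55 °C, acyl transfer of the active ester may divert material, and enantioselection may be incomplete.
- **Fallback:** It sets out from 1 and 2 and comes back at 3.
- **Racemate:** 1,4-Diazabicyclo[2.2.2]octane catalyses the same union without stereocontrol and gives the racemic alcohol 1,1,1,3,3,3-hexafluoropropan-2-yl 2-[hydroxy(3,4,5-trimethoxyphenyl)methyl]prop-2-enoate F6.
- **Resolution:** An acylative kinetic resolution follows, with isobutyric anhydride, i-Pr2NEt and the enantiomer of the isothiourea catalyst HyperBTM that acylates the (S)-alcohol faster. It converts the unwanted half into the (S)-isobutyrate 1,1,1,3,3,3-hexafluoropropan-2-yl 2-[(S)-(2-methylpropanoyloxy)(3,4,5-trimethoxyphenyl)methyl]prop-2-enoate F7. This ester is separated by chromatography from unreacted 3.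

Step 2.
- **What may go wrong:** Alkylation of the hindered, weakly nucleophilic carbinol may be sluggish, the active ester may be hydrolysed on the silver oxide surface, and allylic transposition may occur.
- **Fallback:** It sets out from 3 and comes back at 5.
- **Carbonate:** Allyl chloroformate and pyridine give the mixed carbonate 1,1,1,3,3,3-hexafluoropropan-2-yl 2-[(R)-{[(prop-2-en-1-yloxy)carbonyl]oxy}(3,4,5-trimethoxyphenyl)methyl]prop-2-enoate F8.
- **Decarboxylative O-allylation:** The zerovalent palladium complex Pd(PPh3)4 ionises the unsubstituted allyl terminus. Carbon dioxide is lost and the alkoxide recombines with the π-allyl complex, with retention at the carbinol carbon.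

Further compounds
F1 | step 4 | [(2R)-2-(3,4,5-trimethoxyphenyl)-2,5-dihydrofuran-3-yl]methanol | OCC1=CCO[C@@H]1c1cc(OC)c(OC)c(OC)c1
F2 | step 4 | tert-butyldimethyl{[(2R)-2-(3,4,5-trimethoxyphenyl)-2,5-dihydrofuran-3-yl]methoxy}silane | CC(C)(C)[Si](C)(C)OCC1=CCO[C@@H]1c1cc(OC)c(OC)c(OC)c1
F3 | step 4 | (3R,4R,5S)-4-{[(tert-butyldimethylsilyl)oxy]methyl}-5-(3,4,5-trimethoxyphenyl)oxolan-3-ol | O[C@H]1CO[C@H](c2cc(OC)c(OC)c(OC)c2)[C@@H]1CO[Si](C)(C)C(C)(C)C
F4 | step 4 | tert-butyl{[(2S,3S,4S)-4-iodo-2-(3,4,5-trimethoxyphenyl)oxolan-3-yl]methoxy}dimethylsilane | I[C@@H]1CO[C@H](c2cc(OC)c(OC)c(OC)c2)[C@@H]1CO[Si](C)(C)C(C)(C)C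
F5 | step 4 | tert-butyldimethylsilyl ether of the target, (2S,3S,4R) | COc1cc(C(=O)[C@H]2CO[C@H](c3cc(OC)c(OC)c(OC)c3)[C@@H]2CO[Si](C)(C)C(C)(C)C)cc(OC)c1OC
F6 | step 1 | racemic 1,1,1,3,3,3-hexafluoropropan-2-yl 2-[hydroxy(3,4,5-trimethoxyphenyl)methyl]prop-2-enoate | C=C(C(=O)OC(C(F)(F)F)C(F)(F)F)C(O)c1cc(OC)c(OC)c(OC)c1
F7 | step 1 | 1,1,1,3,3,3-hexafluoropropan-2-yl 2-[(S)-(2-methylpropanoyloxy)(3,4,5-trimethoxyphenyl)methyl]prop-2-enoate | C=C(C(=O)OC(C(F)(F)F)C(F)(F)F)[C@@H](OC(=O)C(C)C)c1cc(OC)c(OC)c(OC)c1
F8 | step 2 | 1,1,1,3,3,3-hexafluoropropan-2-yl 2-[(R)-{[(prop-2-en-1-yloxy)carbonyl]oxy}(3,4,5-trimethoxyphenyl)methyl]prop-2-enoate | C=CCOC(=O)O[C@H](c1cc(OC)c(OC)c(OC)c1)C(=C)C(=O)OC(C(F)(F)F)C(F)(F)F
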